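- The ratio of D to X at the end needs few of the given numbers, so I test each before I reckon it. Percentages are of the J charged.

| setting | alpha | theta | flask |
|---|---|---|---|
| J | 0.085 M | 0.085 M | 0.085 M |
| Z | 0.255 M | 0.255 M | 0.255 M |
| Q | 0.24 mM | 0.37 mM | 0.17 mM |
| L | 0.14 mM | 0.14 mM | 0.14 mM |
| remark | run made earlier | run made earlier |  |
| time |  |  | 12 d |

| run | time / d | D / % | X / % | J / % |
|---|---|---|---|---|
| alpha | 1.25 | 62.2 | 15.5 | 24.2 |
| alpha | 2.50 | 54.0 | 22.8 | 21.6 |
| alpha | 6.00 | 47.9 | 32.6 | 20.5 |
| alpha | 15.0 | 47.5 | 34.9 | 20.9 |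
| theta | 1.67 | 58.9 | 18.4 | 21.1 |
| theta | 5.00 | 47.1 | 33.8 | 19.3 |
| theta | 10.0 | 47.3 | 34.9 | 19.3 |
| theta | 15.0 | 45.2 | 34.9 | 18.2 |

(standard deviation of a reading: 1 percentage point)



- ratio of D to X at 10 min
- ratio of D to X at 12 d
- which of D and X there is more of at 12 d

- J, Z and L are charged alike in alpha, theta and the flask, so Q and time are what I have left to test.
- Q shows little in the late ratios of the two runs. Theta has 1.54 times the alpha charge, yet the late ratios, 1.36 in alpha and 1.33 in theta, differ by less than theta's last two readings differ from each other. The flask's Q, 0.708 of the alpha charge, lies outside both runs, though.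
- Time is the correction. X closes on its plateau at 0.470 d⁻¹ in alpha, and theta reads no faster, 0.449 d⁻¹. At the alpha rate, 0.356 % of the way stays open at 12 d.
- My number starts from the plateau ratio, D over X once the percentages stop moving (thermodynamic control): 1.34. The open gap adds 0.00836, far less than the theta spread, and gives 1.35, so D leads. Alpha's first reading lies much later than 10 min, so I commit to no early ratio.
- The forecast says 40 at 10 min, 1.36 at 12 d, a little above mine, and D ahead: “the equilibrium D/X is about 1.35”.
- The flask gives 35.1 at 10 min and 1.32 at 12 d, with D ahead, and a tenfold time changes little. The plateau ratio times the flask's 35.0 % of X gives 46.9 % of D; the flask holds 46.0 %.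

    J + Z ⇌ D (K = 13.0 M⁻¹, k = 0.0298 M⁻¹ min⁻¹)
    J + Z ⇌ X (K = 10.0 M⁻¹, k = 8.27 × 10⁻⁴ M⁻¹ min⁻¹)
    D + Q ⇌ X + Q, rate k3*[Q]*[D] forward; the back reaction follows from the equilibrium constant (k = 11.4 M⁻¹ min⁻¹)
    2 Q ⇌ E, settled at all times (K = 1.80 × 10⁶ M⁻¹)
    Q + L ⇌ G (K = 12000 M⁻¹, k = 95.0 M⁻¹ min⁻¹)

- The neighbour flask with 0.34 M of J, its other charges and time as in the flask, gets the plateau ratio 1.34 from me; the computed ratio at 12 d is 1.32, from 32.7 % of D and 24.9 % of X, with J holding most of the J charged.

All runs were generated by integration for substances that don't exist; the scatter is artificial.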